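**Retrosynthetic overview**
1. The C11-OH/C13-Cl chlorohydrin is installed last, from the exocyclic C11=C13 alkene of an α-methylene lactone (face-selective dihydroxylation, then chlorination of the primary alcohol).
2. Ring C (γ-lactone O–C12–C11–C7–C6) is disconnected to CO2 plus a macrocyclic cis-5,6-epoxide carrying a 1-bromoethenyl group on C7. The enabling feature: the lactone oxygen on C6 is anti to the free hydroxyl on C5 (the pattern of a trans-opened cis-epoxide), and C6 is 1,3 to C11 through C7, so a carboxylate grown on C11 sits behind the C6–O bond of the epoxide.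
3. The epoxide comes from the (Z)-C5=C6 alkene of ring B (ten-membered carbocycle, i.e. nine-membered oxacycle bridged by the furanone), oxidised under direction of the C8/C9 hydroxyls; ring B is closed by ring-closing metathesis at C5=C6.
4. C9–C10 is made by aldol addition of a 3(2H)-furanone enolate (ring A; C4 set by auxiliary methylation) to an α-silyloxy aldehyde (C7/C8 from Sharpless epoxidation and alkynyl epoxide opening; alkyne converted to the 2-bromoalkene).
5. Order of ring formation: ring A (furanone), ring B (macrocycle), epoxide, ring C (lactone).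

Key step: step 17

Remark on the chemistry: locants C1–C13 follow germacranolide numbering of the target (C1 ketone, C2=C3, ether O between C3 and C10, C4 and C10 each bearing a methyl, C12 lactone carbonyl, C13 the CH2Cl carbon); the ester is the (E)-2-methylbut-2-enoate (tiglate), as the SMILES requires.

**Step 1**
Reactants: 1 (4R)-4-benzyl-1,3-oxazolidin-2-one; 2 but-3-enoic acid
Product: 4 (4R)-4-benzyl-3-(but-3-enoyl)-1,3-oxazolidin-2-one, via but-3-enoic pivalic anhydride 3 (not isolated)
Conditions: 2, t-BuCOCl, Et3N, THF, −20 °C; then 1, LiCl, −20 °C → rt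
Reagents that add atoms: none
Why: N-acylation of the oxazolidinone through the mixed pivalic anhydride is a standard imide synthesis that should leave the β,γ-alkene unconjugated; no stereocentre is formed.

**Step 2**
Reactants: 4 (4R)-4-benzyl-3-(but-3-enoyl)-1,3-oxazolidin-2-one
Product: 6 (4R)-4-benzyl-3-[(2R)-2-methylbut-3-enoyl]-1,3-oxazolidin-2-one, via sodium dienolate 5 (not isolated)
Conditions: NaN(SiMe3)2, THF, −78 °C; MeI, −78 → −40 °C
Reagents that add atoms: iodomethane, CI
Why: Evans auxiliary alkylation, in which the chelated (Z)-enolate should be methylated at the α-carbon on the face away from the benzyl group, setting with the (R)-auxiliary the (2R) centre that becomes C4.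

**Step 3**
Reactants: 6 (4R)-4-benzyl-3-[(2R)-2-methylbut-3-enoyl]-1,3-oxazolidin-2-one
Product: 7 (2R)-N-methoxy-N,2-dimethylbut-3-enamide
Conditions: MeNH(OMe)·HCl, AlMe3, CH2Cl2, 0 °C → rt; aq. HCl work-up
Reagents that add atoms: N,O-dimethylhydroxylamine hydrochloride, CNOC.Cl
Why: aluminium-amide transamidation of the N-acyloxazolidinone to the Weinreb amide is non-enolising, so the α-stereocentre and the β,γ-alkene should survive while the auxiliary is released.

**Step 4**
Reactants: 7 (2R)-N-methoxy-N,2-dimethylbut-3-enamide; 8 3-hydroxybutan-2-one (racemic)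
Product: 11 5-[(2R)-but-3-en-2-yl]-2-methylfuran-3(2H)-one (both C2 epimers), via dilithio acetoin dianion 9 (not isolated), via hydroxy diketone 10 (not isolated)
Conditions: 8 (2.5 equiv), LiN(iPr)2 (5 equiv), THF, −78 °C; 7, −78 → 0 °C; then 2 M aq. HCl, THF, rt
Reagents that add atoms: none
Why: Claisen-type acylation of the kinetic methyl-ketone enolate by the Weinreb amide should give the α′-hydroxy 1,3-diketone, which on acid closes through the hydroxyl onto the distal carbonyl and dehydrates to the 3(2H)-furanone (ring A), the excess enolate holding the product as its diketonate so that the C4 centre is not epimerised.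

**Step 5**
Reactants: 12 (2E)-penta-2,4-dien-1-ol
Product: 13 [(2R,3R)-3-ethenyloxiran-2-yl]methanol
Conditions: Ti(OiPr)4 (10 mol %), D-(−)-diisopropyl tartrate (12 mol %), t-BuOOH, 4 Å molecular sieves, CH2Cl2, −20 °C
Reagents that add atoms: tert-butyl hydroperoxide, CC(C)(C)OO
Why: Sharpless asymmetric epoxidation oxidises only the allylic double bond of the dienol, and the D-tartrate ligand should give the (2R,3R)-epoxide, fixing C8 and (after inversion in step 7) C7.

**Step 6**
Reactants: 13 [(2R,3R)-3-ethenyloxiran-2-yl]methanol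
Product: 14 tert-butyl{[(2R,3R)-3-ethenyloxiran-2-yl]methoxy}dimethylsilane
Conditions: t-BuMe2SiCl, imidazole, CH2Cl2, 0 °C → rt
Reagents that add atoms: tert-butyl(chloro)dimethylsilane, CC(C)(C)[Si](C)(C)Cl
Why: routine silylation of the primary alcohol, so that the Lewis-acid-mediated epoxide opening is not diverted by a free hydroxyl; no stereocentre changes.

**Step 7**
Reactants: 14 tert-butyl{[(2R,3R)-3-ethenyloxiran-2-yl]methoxy}dimethylsilane
Product: 15 (2S,3R)-1-[(tert-butyldimethylsilyl)oxy]-3-ethenylpent-4-yn-2-ol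
Conditions: HC≡CH, n-BuLi, THF, −78 °C; BF3·OEt2; then 14, −78 °C
Reagents that add atoms: acetylene, C#C
Why: BF3-promoted epoxide opening by lithium acetylide should occur by SN2 at the allylic carbon (C7), activated by the vinyl group and remote from the electron-withdrawing CH2OSi, with inversion, giving the 7,8-anti arrangement.

**Step 8**
Reactants: 15 (2S,3R)-1-[(tert-butyldimethylsilyl)oxy]-3-ethenylpent-4-yn-2-ol
Product: 16 (2S,3R)-1,2-bis[(tert-butyldimethylsilyl)oxy]-3-ethenylpent-4-yne
Conditions: t-BuMe2SiOTf, 2,6-lutidine, CH2Cl2, −78 → 0 °C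
Reagents that add atoms: tert-butyldimethylsilyl trifluoromethanesulfonate, CC(C)(C)[Si](C)(C)OS(=O)(=O)C(F)(F)F
Why: silyl triflate silylation of the hindered secondary alcohol; the bulky O-silyl group later enforces non-chelated (Felkin–Anh) addition to the C9 aldehyde.

**Step 9**
Reactants: 16 (2S,3R)-1,2-bis[(tert-butyldimethylsilyl)oxy]-3-ethenylpent-4-yne
Product: 18 (3S,4S)-2-bromo-4,5-bis[(tert-butyldimethylsilyl)oxy]-3-ethenylpent-1-ene, via alkenylborane 17 (not isolated)
Conditions: B-bromo-9-borabicyclo[3.3.1]nonane, CH2Cl2, 0 °C; then AcOH, 0 °C → rt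
Reagents that add atoms: B-bromo-9-borabicyclo[3.3.1]nonane, BrB1C2CCCC1CCC2
Why: syn-bromoboration of the terminal alkyne places bromine on the internal carbon (C11) and boron on the terminus, and protonolysis of the C–B bond should give the 2-bromo-1-alkene without touching the monosubstituted alkene or the silyl ethers.

**Step 10**
Reactants: 18 (3S,4S)-2-bromo-4,5-bis[(tert-butyldimethylsilyl)oxy]-3-ethenylpent-1-ene
Product: 19 (2S,3S)-4-bromo-2-[(tert-butyldimethylsilyl)oxy]-3-ethenylpent-4-en-1-ol
Conditions: HF·pyridine, pyridine, THF, 0 °C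
Reagents that add atoms: none
Why: buffered HF·pyridine should cleave the primary silyl ether much faster than the secondary one, a standard selective desilylation.

**Step 11**
Reactants: 19 (2S,3S)-4-bromo-2-[(tert-butyldimethylsilyl)oxy]-3-ethenylpent-4-en-1-ol
Product: 20 (2S,3S)-4-bromo-2-[(tert-butyldimethylsilyl)oxy]-3-ethenylpent-4-enal
Conditions: Dess–Martin periodinane, CH2Cl2, 0 °C → rt; used crude
Reagents that add atoms: none
Why: Dess–Martin oxidation gives the α-silyloxy aldehyde under non-basic conditions, so the C8 centre should not epimerise.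

**Step 12**
Reactants: 11 5-[(2R)-but-3-en-2-yl]-2-methylfuran-3(2H)-one; 20 (2S,3S)-4-bromo-2-[(tert-butyldimethylsilyl)oxy]-3-ethenylpent-4-enal
Product: 22 (2S)-2-{(1S,2S,3S)-4-bromo-2-[(tert-butyldimethylsilyl)oxy]-3-ethenyl-1-hydroxypent-4-en-1-yl}-5-[(2R)-but-3-en-2-yl]-2-methylfuran-3(2H)-one, via lithium furanolate 21 (not isolated)
Conditions: 11 (1.3 equiv), LiN(iPr)2, THF, −78 °C; then 20, −78 °C; AcOH quench at −78 °C
Reagents that add atoms: none
Why: aldol addition of the aromatic 3-oxidofuran (formed by removing the acidic C10–H) through C10, in which a Zimmerman–Traxler chair with the methyl cis to the enolate oxygen should place the C10 methyl syn to the new C9 hydroxyl, and Felkin–Anh attack anti to the bulky α-silyloxy group should set C9 anti to the C8 oxygen.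

**Step 13**
Reactants: 22 (the aldol adduct, a diene)
Product: 23 (4R,5Z,7S,8S,9S,10S)-7-(1-bromoethenyl)-8-[(tert-butyldimethylsilyl)oxy]-9-hydroxy-4,10-dimethyl-3,10-epoxycyclodeca-2,5-dien-1-one
Conditions: second-generation Hoveyda–Grubbs catalyst RuCl2(=CH-C6H4-2-OiPr)(H2IMes) (10 mol %), 1,4-benzoquinone (20 mol %), toluene (1 mM), 80 °C
Reagents that add atoms: none
Why: ring-closing metathesis of the two monosubstituted alkenes should close ring B with the (Z)-C5=C6 geometry that the ring size enforces, the 1-bromoethenyl group and the furanone double bond being too hindered or electron-poor to compete and benzoquinone suppressing migration of the C4 vinyl group; metathesis closure of 3(2H)-furanone-bridged medium rings is precedented.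

**Step 14**
Reactants: 23 (the 8-O-silyl macrocycle)
Product: 24 (4R,5Z,7S,8S,9S,10S)-7-(1-bromoethenyl)-8,9-dihydroxy-4,10-dimethyl-3,10-epoxycyclodeca-2,5-dien-1-one
Conditions: HF·pyridine, THF, 0 °C → rt
Reagents that add atoms: none
Why: acidic fluoride removes the secondary silyl ether without base, which the retro-aldol-prone β-hydroxy ketone would not tolerate, and frees the C8 hydroxyl that directs the next step.

**Step 15**
Reactants: 24 (the 8,9-diol)
Product: 25 (4R,5S,6R,7R,8S,9S,10S)-7-(1-bromoethenyl)-8,9-dihydroxy-4,10-dimethyl-3,10:5,6-diepoxycyclodec-2-en-1-one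
Conditions: VO(acac)2 (5 mol %), t-BuOOH, CH2Cl2, 0 °C → rt
Reagents that add atoms: tert-butyl hydroperoxide, CC(C)(C)OO
Why: vanadium-catalysed hydroxyl-directed epoxidation, in which the vanadate ester of the homoallylic C8 hydroxyl (helped by the C9 hydroxyl on the same side) should deliver oxygen to the alkene face cis to these hydroxyls and 1,3-syn to O8, giving the cis-epoxide with C5 in its final configuration and C6 in the inverted one, while the other alkenes carry no directing group.

**Step 16**
Reactants: 25 (the epoxy diol)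
Product: 26 (4R,5S,6R,7S,8S,9S,10S)-7-(1-bromoethenyl)-9-hydroxy-4,10-dimethyl-1-oxo-3,10:5,6-diepoxycyclodec-2-en-8-yl (2E)-2-methylbut-2-enoate
Conditions: (E)-2-methylbut-2-enoyl chloride, pyridine, 4-(dimethylamino)pyridine (cat.), CH2Cl2, 0 °C
Reagents that add atoms: (E)-2-methylbut-2-enoyl chloride, C/C=C(\C)C(=O)Cl
Why: acylation should take place at the C8 hydroxyl because the C9 hydroxyl is neopentylic (next to quaternary C10) and hydrogen-bonded to the C1 ketone; the tiglate geometry comes from the acid chloride.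

**Step 17**
Reactants: 26 (the 8-tiglate of the epoxy bromoalkene)
Product: 28 (4R,5S,6S,7S,8S,9S,10S)-5,9-dihydroxy-1-oxo-3,10-epoxygermacra-2,11(13)-dien-12,6-olid-8-yl (2E)-2-methylbut-2-enoate, via epoxy acrylic acid 27 (not isolated)
Conditions: NiBr2(dme) (10 mol %), neocuproine (20 mol %), Mn powder (3 equiv), CO2 (1 atm), DMF, 25 °C; then 1 M aq. HCl, 0 °C → rt
Reagents that add atoms: carbon dioxide, O=C=O
Why: Manganese reduces the divalent nickel precatalyst to zerovalent nickel, which inserts into the C11–Br bond; one-electron reduction gives a monovalent alkenylnickel that adds to CO2 (C12–C11 bond), and the resulting carboxylate opens the cis-epoxide at C6 from the rear (O–C6 bond), the mild acid work-up completing the lactonisation. The closest known reaction types are the nickel-catalysed reductive carboxylation of alkenyl and aryl halides with CO2 under manganese and the ready lactonisation of γ,δ-epoxy acids. Ring C closes in the 5-exo-tet mode at C6 (6-endo attack at C5 is disfavoured), and because the carboxylate enters anti to the epoxide oxygen the lactone is trans-fused to ring B. C6 is set by inversion at the epoxide carbon, C5 keeps the epoxide oxygen with retention as the free hydroxyl, and both therefore follow from the epoxide configuration set in step 15; C7 is untouched. The step needs the alkenyl bromide to be activated in the presence of the epoxide, the furanone, the tiglate and the free C9 hydroxyl: zerovalent nickel adds to a C(sp2)–Br bond much faster than to a dialkyl epoxide, a carboxylate (unlike an acylmetal) cannot be captured by the C9 hydroxyl, and that hydroxyl lies on the epoxide-oxygen side of C6 and so cannot compete in the rear-side opening.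

**Step 18**
Reactants: 28 (the α-methylene lactone)
Product: 29 (4R,5S,6S,7S,8S,9S,10S,11R)-5,9,11,13-tetrahydroxy-1-oxo-3,10-epoxygermacr-2-en-12,6-olid-8-yl (2E)-2-methylbut-2-enoate
Conditions: OsO4 (5 mol %), N-methylmorpholine N-oxide (1.1 equiv), acetone–H2O, 0 °C
Reagents that add atoms: N-methylmorpholine N-oxide, C[N+]1([O-])CCOCC1; water, O
Why: catalytic dihydroxylation (Upjohn conditions) should select the unhindered 1,1-disubstituted exocyclic alkene over the trisubstituted tiglate and the furanone double bond, and attack on the face of C11=C13 opposite to the C8 tigloyloxy group (the side of H7) sets the C11 hydroxyl.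

**Step 19**
Reactants: 29 (the 11,13-diol)
Product: 30 (4R,5S,6S,7S,8S,9S,10S,11S)-13-chloro-5,9,11-trihydroxy-1-oxo-3,10-epoxygermacr-2-en-12,6-olid-8-yl (2E)-2-methylbut-2-enoate (CNP0340393.1)
Conditions: PPh3, CCl4, pyridine, 40 °C
Reagents that add atoms: tetrachloromethane, ClC(Cl)(Cl)Cl
Why: the Appel reaction should chlorinate only the primary C13 hydroxyl in the presence of the secondary (C5, C9) and tertiary (C11) ones, and C11 keeps its configuration because substitution occurs at C13 (directly, or through a spiro-epoxide that chloride reopens at CH2).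

**Compound list**
1 | (4R)-4-benzyl-1,3-oxazolidin-2-one | O=C1N[C@H](Cc2ccccc2)CO1 | starting material
2 | but-3-enoic acid | C=CCC(=O)O | starting material
3 | but-3-enoic 2,2-dimethylpropanoic anhydride | C=CCC(=O)OC(=O)C(C)(C)C | intermediate
4 | (4R)-4-benzyl-3-(but-3-enoyl)-1,3-oxazolidin-2-one | C=CCC(=O)N1[C@H](Cc2ccccc2)COC1=O | intermediate
5 | sodium (Z)-dienolate of 4 | [Na+].[O-]/C(=C\C=C)N1[C@H](Cc2ccccc2)COC1=O | intermediate
6 | (4R)-4-benzyl-3-[(2R)-2-methylbut-3-enoyl]-1,3-oxazolidin-2-one | C=C[C@@H](C)C(=O)N1[C@H](Cc2ccccc2)COC1=O | intermediate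
7 | (2R)-N-methoxy-N,2-dimethylbut-3-enamide | CON(C)C(=O)[C@H](C)C=C | intermediate
8 | 3-hydroxybutan-2-one (racemic) | CC(O)C(C)=O | starting material
9 | dilithium 3-oxidobut-1-en-2-olate | [Li+].[Li+].C=C([O-])C(C)[O-] | intermediate
10 | (6R)-2-hydroxy-6-methyloct-7-ene-3,5-dione (both C2 epimers) | CC(O)C(=O)CC(=O)[C@H](C)C=C | intermediate
11 | 5-[(2R)-but-3-en-2-yl]-2-methylfuran-3(2H)-one (both C2 epimers) | CC1OC(=CC1=O)[C@H](C)C=C | intermediate
12 | (2E)-penta-2,4-dien-1-ol | OC/C=C/C=C | starting material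
13 | [(2R,3R)-3-ethenyloxiran-2-yl]methanol | OC[C@H]1O[C@@H]1C=C | intermediate
14 | tert-butyl{[(2R,3R)-3-ethenyloxiran-2-yl]methoxy}dimethylsilane | CC(C)(C)[Si](C)(C)OC[C@H]1O[C@@H]1C=C | intermediate
15 | (2S,3R)-1-[(tert-butyldimethylsilyl)oxy]-3-ethenylpent-4-yn-2-ol | CC(C)(C)[Si](C)(C)OC[C@@H](O)[C@H](C=C)C#C | intermediate
16 | (2S,3R)-1,2-bis[(tert-butyldimethylsilyl)oxy]-3-ethenylpent-4-yne | CC(C)(C)[Si](C)(C)OC[C@@H](O[Si](C)(C)C(C)(C)C)[C@H](C=C)C#C | intermediate
17 | 9-[(1Z,3S,4S)-2-bromo-4,5-bis[(tert-butyldimethylsilyl)oxy]-3-ethenylpent-1-en-1-yl]-9-borabicyclo[3.3.1]nonane | CC(C)(C)[Si](C)(C)OC[C@@H](O[Si](C)(C)C(C)(C)C)[C@H](C=C)/C(Br)=C/B1C2CCCC1CCC2 | intermediate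
18 | (3S,4S)-2-bromo-4,5-bis[(tert-butyldimethylsilyl)oxy]-3-ethenylpent-1-ene | CC(C)(C)[Si](C)(C)OC[C@@H](O[Si](C)(C)C(C)(C)C)[C@H](C=C)C(Br)=C | intermediate
19 | (2S,3S)-4-bromo-2-[(tert-butyldimethylsilyl)oxy]-3-ethenylpent-4-en-1-ol | OC[C@@H](O[Si](C)(C)C(C)(C)C)[C@H](C=C)C(Br)=C | intermediate
20 | (2S,3S)-4-bromo-2-[(tert-butyldimethylsilyl)oxy]-3-ethenylpent-4-enal | O=C[C@@H](O[Si](C)(C)C(C)(C)C)[C@H](C=C)C(Br)=C | intermediate
21 | lithium 5-[(2R)-but-3-en-2-yl]-2-methylfuran-3-olate | [Li+].CC1=C([O-])C=C(O1)[C@H](C)C=C | intermediate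
22 | (2S)-2-{(1S,2S,3S)-4-bromo-2-[(tert-butyldimethylsilyl)oxy]-3-ethenyl-1-hydroxypent-4-en-1-yl}-5-[(2R)-but-3-en-2-yl]-2-methylfuran-3(2H)-one | C=C[C@@H](C)C1=CC(=O)[C@@](C)(O1)[C@@H](O)[C@@H](O[Si](C)(C)C(C)(C)C)[C@H](C=C)C(Br)=C | intermediate
23 | (4R,5Z,7S,8S,9S,10S)-7-(1-bromoethenyl)-8-[(tert-butyldimethylsilyl)oxy]-9-hydroxy-4,10-dimethyl-3,10-epoxycyclodeca-2,5-dien-1-one | CC(C)(C)[Si](C)(C)O[C@H]1[C@@H](C(Br)=C)/C=C\[C@@H](C)C2=CC(=O)[C@@](C)(O2)[C@H]1O | intermediate
24 | (4R,5Z,7S,8S,9S,10S)-7-(1-bromoethenyl)-8,9-dihydroxy-4,10-dimethyl-3,10-epoxycyclodeca-2,5-dien-1-one | O[C@H]1[C@@H](C(Br)=C)/C=C\[C@@H](C)C2=CC(=O)[C@@](C)(O2)[C@H]1O | intermediate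
25 | (4R,5S,6R,7R,8S,9S,10S)-7-(1-bromoethenyl)-8,9-dihydroxy-4,10-dimethyl-3,10:5,6-diepoxycyclodec-2-en-1-one | O[C@H]1[C@@H](C(Br)=C)[C@H]3O[C@H]3[C@@H](C)C2=CC(=O)[C@@](C)(O2)[C@H]1O | intermediate
26 | (4R,5S,6R,7S,8S,9S,10S)-7-(1-bromoethenyl)-9-hydroxy-4,10-dimethyl-1-oxo-3,10:5,6-diepoxycyclodec-2-en-8-yl (2E)-2-methylbut-2-enoate | C/C=C(\C)C(=O)O[C@H]1[C@@H](C(Br)=C)[C@H]3O[C@H]3[C@@H](C)C2=CC(=O)[C@@](C)(O2)[C@H]1O | intermediate
27 | 2-[(4R,5S,6R,7S,8S,9S,10S)-9-hydroxy-4,10-dimethyl-1-oxo-8-{[(2E)-2-methylbut-2-enoyl]oxy}-3,10:5,6-diepoxycyclodec-2-en-7-yl]prop-2-enoic acid (formed as its manganese salt) | C/C=C(\C)C(=O)O[C@H]1[C@@H](C(=C)C(=O)O)[C@H]3O[C@H]3[C@@H](C)C2=CC(=O)[C@@](C)(O2)[C@H]1O | intermediate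
28 | (4R,5S,6S,7S,8S,9S,10S)-5,9-dihydroxy-1-oxo-3,10-epoxygermacra-2,11(13)-dien-12,6-olid-8-yl (2E)-2-methylbut-2-enoate | C/C=C(\C)C(=O)O[C@H]1[C@@H]2[C@H](OC(=O)C2=C)[C@@H](O)[C@@H](C)C2=CC(=O)[C@@](C)(O2)[C@H]1O | intermediate
29 | (4R,5S,6S,7S,8S,9S,10S,11R)-5,9,11,13-tetrahydroxy-1-oxo-3,10-epoxygermacr-2-en-12,6-olid-8-yl (2E)-2-methylbut-2-enoate | C/C=C(\C)C(=O)O[C@H]1[C@@H]2[C@H](OC(=O)[C@]2(O)CO)[C@@H](O)[C@@H](C)C2=CC(=O)[C@@](C)(O2)[C@H]1O | intermediate
30 | (4R,5S,6S,7S,8S,9S,10S,11S)-13-chloro-5,9,11-trihydroxy-1-oxo-3,10-epoxygermacr-2-en-12,6-olid-8-yl (2E)-2-methylbut-2-enoate | C/C=C(\C)C(=O)O[C@H]1[C@@H]2[C@H](OC(=O)[C@]2(O)CCl)[C@@H](O)[C@@H](C)C2=CC(=O)[C@@](C)(O2)[C@H]1O | target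

**Step count and risks**
Total step count: 19. Longest linear sequence: 15 steps (steps 5 to 19, from 12); the furanone branch (steps 1 to 4) joins at step 12.

The three steps most likely to fail:

Step 15: oxygen may be delivered to the wrong face of the ring alkene, or not at all; a non-directed oxidant would be expected to attack the other face, so the step depends on delivery from the C8/C9 hydroxyls across a medium ring. The fallback replaces metal-alkoxide delivery by a tethered carbonate and an external iodonium. It sets out from 24: Boc2O and 4-(dimethylamino)pyridine should acylate the less hindered C8 hydroxyl to give the 8-O-tert-butyl carbonate F1, and Me3SiOTf with 2,6-lutidine masks the C9 hydroxyl as the trimethylsilyl ether F2 so that it cannot form an ether. IBr in toluene at −80 °C then places iodine on the open face while the carbonate oxygen closes on C6 from the side of O8 (six-membered ring, 1,3-syn), giving the cyclic iodocarbonate F3. K2CO3 in MeOH at 0 °C cleaves the carbonate and the silyl ether, and the C6 alkoxide displaces iodide at C5 with inversion; the route is rejoined at 25.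

Step 17: the carboxylation may be incomplete or unselective (protodebromination by the free hydroxyl, or opening of the epoxide by bromide before the carboxylate exists). The fallback separates metalation from CO2 capture. It sets out from 26: Miyaura borylation (PdCl2(dppf), bis(pinacolato)diboron, KOAc, dioxane, 60 °C) gives the alkenyl pinacolboronate F4. Copper-catalysed carboxylation of the boronate (CuI, a bis(oxazoline) ligand, CsF, CO2 at 1 atm, DMF, 60 °C) followed by aqueous HCl gives acid 27, which lactonises as before; the route is rejoined at 28.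

Step 12: the aldol may show poor simple or facial diastereoselection at C9/C10, and the adduct may revert by retro-aldol before the quench. The fallback changes from the closed lithium-enolate transition state to an open Lewis-acid one with no free alkoxide. It sets out from 11: t-BuMe2SiOTf and Et3N give the 3-silyloxyfuran F5, and a Mukaiyama aldol with 20 (BF3·OEt2, CH2Cl2, −78 °C) is expected to keep Felkin–Anh control at C9 while offering the complementary sense of C9/C10 selection; the route is rejoined at 22.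

**Further compounds**
F1 | step 15 | tert-butyl (4R,5Z,7S,8S,9S,10S)-7-(1-bromoethenyl)-9-hydroxy-4,10-dimethyl-1-oxo-3,10-epoxycyclodeca-2,5-dien-8-yl carbonate | CC(C)(C)OC(=O)O[C@H]1[C@@H](C(Br)=C)/C=C\[C@@H](C)C2=CC(=O)[C@@](C)(O2)[C@H]1O
F2 | step 15 | the 9-O-trimethylsilyl ether of F1 | CC(C)(C)OC(=O)O[C@H]1[C@@H](C(Br)=C)/C=C\[C@@H](C)C2=CC(=O)[C@@](C)(O2)[C@H]1O[Si](C)(C)C
F3 | step 15 | cyclic 6,8-carbonate of the 5-iodo-6,8-diol, 9-O-trimethylsilyl ether (iodine on C5, carbonate oxygen on C6 syn to O8) | O=C3O[C@H]1[C@@H](C(Br)=C)[C@@H](O3)[C@H](I)[C@@H](C)C2=CC(=O)[C@@](C)(O2)[C@H]1O[Si](C)(C)C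
F4 | step 17 | the alkenyl pinacolboronate corresponding to 26 (Bpin in place of Br on C11) | C/C=C(\C)C(=O)O[C@H]1[C@@H](C(=C)B4OC(C)(C)C(C)(C)O4)[C@H]3O[C@H]3[C@@H](C)C2=CC(=O)[C@@](C)(O2)[C@H]1O
F5 | step 12 | {5-[(2R)-but-3-en-2-yl]-2-methylfuran-3-yl}oxy(tert-butyl)dimethylsilane | CC1=C(O[Si](C)(C)C(C)(C)C)C=C(O1)[C@H](C)C=C
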